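**Retrosynthetic overview**

- The target is reached last by phenol desilylation, α-face epoxidation of the C6=C7 alkene and Pd/CO aroylation of the C-4 hydroxyl of a trans-fused hydroazulene diol with a protected 4-iodophenol.
- The seven-membered ring is closed last by an intramolecular Wittig reaction (C6=C7) of a keto phosphonium salt.
- Key bond C8–C8a (quaternary centre): an iron-hydride HAT on an exocyclic methylene gives a tertiary cyclopentyl radical that adds to vinyltriphenylphosphonium bromide, anti to the side chain on the neighbouring carbon.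
- The cyclopentane stereotriad (C-3, C-3a, C-4) comes from a SmI2 reductive aldol of an enantioenriched α,β-epoxy cyclopentanone with ketal-protected 3-oxobutanal, followed by methylenation.
- The epoxy ketone comes from catalytic asymmetric epoxidation of 3-isopropylcyclopentenone, made from 3-methoxycyclopentenone and i-PrMgCl; the five-membered ring is bought, the seven-membered ring is formed in step 6.

Assumption: the target is taken exactly as drawn, (3R,3aS,4R,6R,7S,8aR), with the C-4 ester cis to the angular methyl; 5 and 13 are bought as the protected forms of 3-oxobutanal and 4-iodophenol; in step 2 the cinchona-amine pseudoenantiomer that gives the (1S,5R) epoxide is used (the epiquinine-derived amine is written, and its epiquinidine-derived pseudoenantiomer replaces it if the sense of induction is opposite on this substrate).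

Bicyclic compounds use azulene numbering: C-3 (OH, i-Pr), C-3a, C-4 (O), C-6 (Me), C-7, C-8, C-8a (Me).

**Route**

Step 1
Reactants: 1 3-methoxycyclopent-2-en-1-one
Product: 3 3-(propan-2-yl)cyclopent-2-en-1-one, via magnesium alkoxide 2 (not isolated)
Conditions: i-PrMgCl (1.3 equiv), CeCl3 (1.3 equiv), THF, −78 to 0 °C; then 1 M HCl, 0 °C to rt
Reagents that add atoms: isopropylmagnesium chloride CC(C)[Mg]Cl; water O
Why: 1,2-addition to the vinylogous ester followed by acid hydrolysis with loss of methanol and water transposes the carbonyl (Stork–Danheiser sequence) to the 3-alkyl enone; no stereocentre is formed.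

Step 2
Reactants: 3 3-(propan-2-yl)cyclopent-2-en-1-one
Product: 4 (1S,5R)-5-(propan-2-yl)-6-oxabicyclo[3.1.0]hexan-2-one
Conditions: 9-amino(9-deoxy)epiquinine (10 mol%), CF3CO2H (20 mol%), 50% aq. H2O2 (1.5 equiv), dioxane, 30–50 °C
Reagents that add atoms: hydrogen peroxide OO
Why: iminium activation by the chiral primary amine salt, conjugate addition of hydrogen peroxide and ring closure of the β-peroxy enamine (Weitz–Scheffer-type nucleophilic epoxidation) set C-1 and C-5 together, the catalyst shielding one face of the enone.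

Step 3
Reactants: 4 (1S,5R)-5-(propan-2-yl)-6-oxabicyclo[3.1.0]hexan-2-one; 5 2-(2-methyl-1,3-dioxolan-2-yl)acetaldehyde
Product: 7 (2S,3R)-3-hydroxy-2-[(1R)-1-hydroxy-2-(2-methyl-1,3-dioxolan-2-yl)ethyl]-3-(propan-2-yl)cyclopentan-1-one, via samarium enolate 6 (not isolated)
Conditions: SmI2 (2.2 equiv), THF, −78 °C, 4 and 5 (1.1 equiv) added together; pH 7 buffer quench at −78 °C
Reagents that add atoms: none
Why: two single-electron transfers from samarium diiodide cleave the α C–O bond of the epoxy ketone through the ketyl and α-keto radical to a regiodefined enolate of trivalent samarium (reductive aldol of an α,β-epoxy ketone), which adds to the aldehyde through a chair transition state (ring-locked E enolate gives the anti aldol, C-1′ R) on the face syn to the samarium-bound tertiary alkoxide and anti to isopropyl (C-2 S), the tertiary C–O centre being retained.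

Step 4
Reactants: 7 (2S,3R)-3-hydroxy-2-[(1R)-1-hydroxy-2-(2-methyl-1,3-dioxolan-2-yl)ethyl]-3-(propan-2-yl)cyclopentan-1-one
Product: 8 (1R,2S)-2-[(1R)-1-hydroxy-2-(2-methyl-1,3-dioxolan-2-yl)ethyl]-3-methylidene-1-(propan-2-yl)cyclopentan-1-ol
Conditions: Zn, CH2Br2, TiCl4 (pre-aged reagent, 4 equiv), THF/CH2Cl2, 0 °C to rt
Reagents that add atoms: dibromomethane BrCBr
Why: the non-basic zinc–titanium methylenation (Takai–Lombardo) converts the hindered, aldol-prone ketone into the exocyclic alkene without retro-aldol, β-elimination or epimerisation at C-2; no new stereocentre is formed.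

Step 5 (key step)
Reactants: 8 (1R,2S)-2-[(1R)-1-hydroxy-2-(2-methyl-1,3-dioxolan-2-yl)ethyl]-3-methylidene-1-(propan-2-yl)cyclopentan-1-ol
Product: 10 {2-[(1R,2S,3R)-3-hydroxy-2-[(1R)-1-hydroxy-3-oxobutyl]-1-methyl-3-(propan-2-yl)cyclopentyl]ethyl}triphenylphosphonium bromide, via ketal phosphonium salt 9 (not isolated)
Conditions: Fe(acac)3 (0.5 equiv), PhSiH3 (2.5 equiv), vinyltriphenylphosphonium bromide (3 equiv), EtOH/(CH2OH)2 5:1, 60 °C; then 1 M HCl, THF, rt
Reagents that add atoms: vinyltriphenylphosphonium bromide C=C[P+](c1ccccc1)(c1ccccc1)c1ccccc1.[Br-]; water O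
Why: Proposed new method: hydrogen-atom transfer from the iron hydride (from Fe(acac)3 and PhSiH3) to the exocyclic methylene creates the angular methyl and a tertiary ring radical, which adds to the unsubstituted terminus of the strongly electron-poor vinylphosphonium salt (Giese addition) on the face anti to the bulky side chain on the adjacent carbon, so the quaternary centre (R) is set with methyl cis and the new two-carbon arm trans to that side chain; the α-phosphonio radical is then reduced by divalent iron and protonated by ethanol to the alkylphosphonium salt, and the acid stage removes the dioxolane; the closest known reactions are the iron-mediated reductive coupling of unactivated alkenes with vinyl sulfones or enones and the photoredox addition of alkyl radicals to vinylphosphonium salts.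

Step 6
Reactants: 10 {2-[(1R,2S,3R)-3-hydroxy-2-[(1R)-1-hydroxy-3-oxobutyl]-1-methyl-3-(propan-2-yl)cyclopentyl]ethyl}triphenylphosphonium bromide
Product: 12 (3R,3aS,4R,8aR)-6,8a-dimethyl-3-(propan-2-yl)-1,2,3,3a,4,5,8,8a-octahydroazulene-3,4-diol, via phosphonium ylide 11 (not isolated)
Conditions: KHMDS (1.05 equiv), THF (0.005 M), −78 °C to rt
Reagents that add atoms: none
Why: the phosphonium α-CH is far more acidic than the hydroxyls or the ketone α-hydrogens, so one equivalent of base gives the non-stabilised ylide, which attacks the tethered methyl ketone and collapses through the oxaphosphetane (intramolecular Wittig olefination) to the trisubstituted alkene, necessarily cis within the seven-membered ring; the trans ring fusion is already fixed and no new stereocentre is formed.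

Step 7
Reactants: 12 (3R,3aS,4R,8aR)-6,8a-dimethyl-3-(propan-2-yl)-1,2,3,3a,4,5,8,8a-octahydroazulene-3,4-diol; 13 tert-butyl(4-iodophenoxy)dimethylsilane
Product: 14 (3R,3aS,4R,8aR)-3-hydroxy-6,8a-dimethyl-3-(propan-2-yl)-1,2,3,3a,4,5,8,8a-octahydroazulen-4-yl 4-[(tert-butyldimethylsilyl)oxy]benzoate
Conditions: Pd(OAc)2 (5 mol%), Xantphos (6 mol%), CO (1 atm), Et3N (3 equiv), DMAP (0.5 equiv), 13 (1.5 equiv), toluene, 80 °C
Reagents that add atoms: carbon monoxide [C-]#[O+]
Why: palladium-catalysed alkoxycarbonylation of the aryl iodide (Heck carbonylation: oxidative addition, CO insertion, acyl transfer through the acylpyridinium) acylates the secondary C-4 hydroxyl while the tertiary C-3 hydroxyl is too hindered to react; no stereocentre is touched.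

Step 8
Reactants: 14 (3R,3aS,4R,8aR)-3-hydroxy-6,8a-dimethyl-3-(propan-2-yl)-1,2,3,3a,4,5,8,8a-octahydroazulen-4-yl 4-[(tert-butyldimethylsilyl)oxy]benzoate
Product: 15 (3R,3aS,4R,6R,7S,8aR)-6,7-epoxy-3-hydroxy-6,8a-dimethyl-3-(propan-2-yl)decahydroazulen-4-yl 4-[(tert-butyldimethylsilyl)oxy]benzoate
Conditions: m-CPBA (1.2 equiv), CH2Cl2, 0 °C
Reagents that add atoms: 3-chloroperoxybenzoic acid OOC(=O)c1cccc(Cl)c1
Why: Prilezhaev epoxidation of the only alkene occurs from the α face because the β face is screened by the angular methyl and the C-4 β-aroyloxy group, which sets C-6 (R) and C-7 (S).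

Step 9
Reactants: 15 (3R,3aS,4R,6R,7S,8aR)-6,7-epoxy-3-hydroxy-6,8a-dimethyl-3-(propan-2-yl)decahydroazulen-4-yl 4-[(tert-butyldimethylsilyl)oxy]benzoate
Product: 16 (3R,3aS,4R,6R,7S,8aR)-6,7-epoxy-3-hydroxy-6,8a-dimethyl-3-(propan-2-yl)decahydroazulen-4-yl 4-hydroxybenzoate
Conditions: TBAF (1.1 equiv), AcOH (1.1 equiv), THF, 0 °C
Reagents that add atoms: none
Why: fluoride cleaves the labile aryl silyl ether while acetic acid buffers the phenoxide, so the benzoate and the epoxide are not attacked (silyl ether deprotection); no stereocentre is touched.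

**Compound list**

1 | 3-methoxycyclopent-2-en-1-one | COC1=CC(=O)CC1 | starting material
2 | chloromagnesium 3-methoxy-1-(propan-2-yl)cyclopent-2-en-1-olate (racemic) | COC1=CC(O[Mg]Cl)(C(C)C)CC1 | intermediate
3 | 3-(propan-2-yl)cyclopent-2-en-1-one | CC(C)C1=CC(=O)CC1 | intermediate
4 | (1S,5R)-5-(propan-2-yl)-6-oxabicyclo[3.1.0]hexan-2-one | CC(C)[C@@]12O[C@@H]1C(=O)CC2 | intermediate
5 | 2-(2-methyl-1,3-dioxolan-2-yl)acetaldehyde (3-oxobutanal as its ethylene ketal) | CC1(CC=O)OCCO1 | starting material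
6 | bis(diiodosamarium) (3R)-3-(propan-2-yl)cyclopent-1-ene-1,3-diolate | CC(C)[C@]1(O[Sm](I)I)CCC(O[Sm](I)I)=C1 | intermediate
7 | (2S,3R)-3-hydroxy-2-[(1R)-1-hydroxy-2-(2-methyl-1,3-dioxolan-2-yl)ethyl]-3-(propan-2-yl)cyclopentan-1-one | CC(C)[C@]1(O)CCC(=O)[C@H]1[C@H](O)CC1(C)OCCO1 | intermediate
8 | (1R,2S)-2-[(1R)-1-hydroxy-2-(2-methyl-1,3-dioxolan-2-yl)ethyl]-3-methylidene-1-(propan-2-yl)cyclopentan-1-ol | CC(C)[C@]1(O)CCC(=C)[C@H]1[C@H](O)CC1(C)OCCO1 | intermediate
9 | {2-[(1R,2S,3R)-3-hydroxy-2-[(1R)-1-hydroxy-2-(2-methyl-1,3-dioxolan-2-yl)ethyl]-1-methyl-3-(propan-2-yl)cyclopentyl]ethyl}triphenylphosphonium bromide | CC(C)[C@]1(O)CC[C@](C)(CC[P+](c2ccccc2)(c2ccccc2)c2ccccc2)[C@H]1[C@H](O)CC1(C)OCCO1.[Br-] | intermediate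
10 | {2-[(1R,2S,3R)-3-hydroxy-2-[(1R)-1-hydroxy-3-oxobutyl]-1-methyl-3-(propan-2-yl)cyclopentyl]ethyl}triphenylphosphonium bromide | CC(C)[C@]1(O)CC[C@](C)(CC[P+](c2ccccc2)(c2ccccc2)c2ccccc2)[C@H]1[C@H](O)CC(C)=O.[Br-] | intermediate
11 | (4R)-4-hydroxy-4-[(1S,2R,5R)-2-hydroxy-5-methyl-2-(propan-2-yl)-5-[2-(triphenyl-λ5-phosphanylidene)ethyl]cyclopentyl]butan-2-one | CC(C)[C@]1(O)CC[C@](C)(CC=P(c2ccccc2)(c2ccccc2)c2ccccc2)[C@H]1[C@H](O)CC(C)=O | intermediate
12 | (3R,3aS,4R,8aR)-6,8a-dimethyl-3-(propan-2-yl)-1,2,3,3a,4,5,8,8a-octahydroazulene-3,4-diol | CC(C)[C@]1(O)CC[C@]2(C)CC=C(C)C[C@@H](O)[C@H]21 | intermediate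
13 | tert-butyl(4-iodophenoxy)dimethylsilane (4-iodophenol as its TBS ether) | CC(C)(C)[Si](C)(C)Oc1ccc(I)cc1 | starting material
14 | (3R,3aS,4R,8aR)-3-hydroxy-6,8a-dimethyl-3-(propan-2-yl)-1,2,3,3a,4,5,8,8a-octahydroazulen-4-yl 4-[(tert-butyldimethylsilyl)oxy]benzoate | CC(C)[C@]1(O)CC[C@]2(C)CC=C(C)C[C@@H](OC(=O)c3ccc(O[Si](C)(C)C(C)(C)C)cc3)[C@H]21 | intermediate
15 | (3R,3aS,4R,6R,7S,8aR)-6,7-epoxy-3-hydroxy-6,8a-dimethyl-3-(propan-2-yl)decahydroazulen-4-yl 4-[(tert-butyldimethylsilyl)oxy]benzoate | CC(C)[C@]1(O)CC[C@]2(C)C[C@@H]3O[C@]3(C)C[C@@H](OC(=O)c3ccc(O[Si](C)(C)C(C)(C)C)cc3)[C@H]21 | intermediate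
16 | (3R,3aS,4R,6R,7S,8aR)-6,7-epoxy-3-hydroxy-6,8a-dimethyl-3-(propan-2-yl)decahydroazulen-4-yl 4-hydroxybenzoate | CC(C)[C@]1(O)CC[C@]2(C)C[C@@H]3O[C@]3(C)C[C@@H](OC(=O)c3ccc(O)cc3)[C@H]21 | target

**Step count and risks**

Total step count: 9. Longest linear sequence: 9 steps (1 to 16).

The three steps most likely to fail:

Step 5 is the least precedented. The vinylphosphonium salt may be consumed by hydride or ethoxide conjugate addition, and the hindered tertiary radical may simply be reduced. The fallback replaces the Wittig ring closure by a Julia-type olefination. Setting out from 8, the same iron-hydride conditions with phenyl vinyl sulfone (an established acceptor) give ketal sulfone F1, whose dioxolane is hydrolysed (1 M HCl, THF) to keto sulfone F2. Both hydroxyls are silylated (Et3SiOTf, 2,6-lutidine) to bis(triethylsilyl) ether F3. LDA (THF, −78 °C) closes the seven-membered ring by addition of the α-sulfonyl carbanion to the methyl ketone, giving β-hydroxy sulfone F4. Reductive elimination with SmI2/HMPA gives bis(triethylsilyl) diene F5, and TBAF returns to 12.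

Step 3 may give poor anti/syn or facial selectivity, or Tishchenko-type over-reduction by excess aldehyde. The fallback separates enolate formation from the aldol. Setting out from 4, SmI2 in the presence of Me3SiCl gives the regiodefined bis(silyl) enol ether F6. MeLi releases lithium enolate F7, and (c-C6H11)2BCl converts it into boron enolate F8, which adds 5 through a tight boron chair transition state (anti) to give silyl-protected aldol F9. Citric acid in MeOH removes the tertiary trimethylsilyl ether and returns to 7. The C-2 centre is thermodynamically biased towards the same trans-to-isopropyl arrangement, so it can be equilibrated if needed.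

Step 7 may be slow because the C-4 hydroxyl is hindered and sits cis to the angular methyl. The fallback makes the acylating agent separately. Setting out from 13, iodine–magnesium exchange (i-PrMgCl·LiCl, THF, −20 °C) gives arylmagnesium chloride F10, CO2 then gives acid F11, and oxalyl chloride with catalytic DMF gives acid chloride F12. F12 acylates 12 (Et3N, DMAP, CH2Cl2, 40 °C) and the route is rejoined at 14.

**Further compounds**

F1 | step 5 | (1R,2S,3R)-3-[2-(benzenesulfonyl)ethyl]-2-[(1R)-1-hydroxy-2-(2-methyl-1,3-dioxolan-2-yl)ethyl]-3-methyl-1-(propan-2-yl)cyclopentan-1-ol | CC(C)[C@]1(O)CC[C@](C)(CCS(=O)(=O)c2ccccc2)[C@H]1[C@H](O)CC1(C)OCCO1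
F2 | step 5 | (4R)-4-[(1S,2R,5R)-5-[2-(benzenesulfonyl)ethyl]-2-hydroxy-5-methyl-2-(propan-2-yl)cyclopentyl]-4-hydroxybutan-2-one | CC(C)[C@]1(O)CC[C@](C)(CCS(=O)(=O)c2ccccc2)[C@H]1[C@H](O)CC(C)=O
F3 | step 5 | bis(triethylsilyl) ether of F2 | CC(C)[C@]1(O[Si](CC)(CC)CC)CC[C@](C)(CCS(=O)(=O)c2ccccc2)[C@H]1[C@H](O[Si](CC)(CC)CC)CC(C)=O
F4 | step 5 | (3R,3aS,4R,8aR)-7-(benzenesulfonyl)-6,8a-dimethyl-3-(propan-2-yl)-3,4-bis[(triethylsilyl)oxy]decahydroazulen-6-ol (mixture at C-6 and C-7) | CC(C)[C@]1(O[Si](CC)(CC)CC)CC[C@]2(C)CC(S(=O)(=O)c3ccccc3)C(C)(O)C[C@@H](O[Si](CC)(CC)CC)[C@H]21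
F5 | step 5 | bis(triethylsilyl) ether of 12 | CC(C)[C@]1(O[Si](CC)(CC)CC)CC[C@]2(C)CC=C(C)C[C@@H](O[Si](CC)(CC)CC)[C@H]21
F6 | step 3 | trimethyl{[(3R)-3-(propan-2-yl)-3-[(trimethylsilyl)oxy]cyclopent-1-en-1-yl]oxy}silane | CC(C)[C@]1(O[Si](C)(C)C)CCC(O[Si](C)(C)C)=C1
F7 | step 3 | lithium (3R)-3-(propan-2-yl)-3-[(trimethylsilyl)oxy]cyclopent-1-en-1-olate | CC(C)[C@]1(O[Si](C)(C)C)CCC(O[Li])=C1
F8 | step 3 | dicyclohexyl{[(3R)-3-(propan-2-yl)-3-[(trimethylsilyl)oxy]cyclopent-1-en-1-yl]oxy}borane | CC(C)[C@]1(O[Si](C)(C)C)CCC(OB(C2CCCCC2)C2CCCCC2)=C1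
F9 | step 3 | (2S,3R)-2-[(1R)-1-hydroxy-2-(2-methyl-1,3-dioxolan-2-yl)ethyl]-3-(propan-2-yl)-3-[(trimethylsilyl)oxy]cyclopentan-1-one | CC(C)[C@]1(O[Si](C)(C)C)CCC(=O)[C@H]1[C@H](O)CC1(C)OCCO1
F10 | step 7 | {4-[(tert-butyldimethylsilyl)oxy]phenyl}magnesium chloride | CC(C)(C)[Si](C)(C)Oc1ccc([Mg]Cl)cc1
F11 | step 7 | 4-[(tert-butyldimethylsilyl)oxy]benzoic acid | CC(C)(C)[Si](C)(C)Oc1ccc(cc1)C(=O)O
F12 | step 7 | 4-[(tert-butyldimethylsilyl)oxy]benzoyl chloride | CC(C)(C)[Si](C)(C)Oc1ccc(cc1)C(Cl)=O
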